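**Strategy.** The hydroazulene core (azulene numbering, C-1 = quaternary carbon) is closed by one intramolecular palladium-catalysed [4+3] cycloaddition that forms C-3a–C-8a and C-5–C-6. It exploits two features of the seven-membered ring: C-3a/C-4/C-5 is a trimethylenemethane unit whose central carbon C-4 bears the methyl group (delivered as an exocyclic methylene from a strained alkylidenecyclopropane), and C-6/C-7/C-8/C-8a is a diene unit whose C-7 bears the ester that becomes the hydroxyisopropyl group. C-1 to C-3 of the cyclopentane act as tether. The precursor is an acyclic alkylidenecyclopropane–dienoate whose quaternary/benzylic stereodiad is set on a dihydrocoumarin template.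

Key step: step 11

Locants: bicyclic compounds carry azulene locants (C-1 quaternary carbon, C-3a ring-fusion CH, C-4 methyl-bearing carbon, C-7 ester/carbinol-bearing carbon, C-8a the other ring-fusion carbon).
Assumption: 16 is drawn cis-fused; its C-8a configuration is erased in step 13 and does not affect the route.

Step 1
Reactants: 1 5,7-dimethoxycoumarin
Product: 2 (4R)-5,7-dimethoxy-4-(2-methylpropyl)chroman-2-one
Conditions: i-BuMgBr (1.5 equiv), CuBr·SMe2 (5 mol %), (R)-1-[(Sp)-2-(dicyclohexylphosphino)ferrocenyl]ethyldiphenylphosphine (6 mol %, or its enantiomer, whichever delivers 4R), t-BuOMe/CH2Cl2, −78 °C; then 1 M HCl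
Reagents that add atoms: isobutylmagnesium bromide, CC(C)C[Mg]Br
Why: Copper-catalysed asymmetric conjugate addition of a Grignard reagent to the coumarin enoate; the chiral diphosphine–copper complex controls the face of C-4 and sets the later benzylic stereocentre.

Step 2
Reactants: 2 (4R)-5,7-dimethoxy-4-(2-methylpropyl)chroman-2-one
Product: 4 (3R,4R)-5,7-dimethoxy-3-methyl-4-(2-methylpropyl)chroman-2-one, via lithium enolate 3 (not isolated)
Conditions: LiN(SiMe3)2 (1.05 equiv), THF, −78 °C; then MeI, −78 → −20 °C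
Reagents that add atoms: iodomethane, CI
Why: Enolate C-alkylation in which methyl should enter trans to the C-4 isobutyl group; this C-3 centre is re-trigonalised in step 3, so its configuration only serves to give one compound.

Step 3
Reactants: 4 (3R,4R)-5,7-dimethoxy-3-methyl-4-(2-methylpropyl)chroman-2-one
Product: 6 (3R,4S)-5,7-dimethoxy-3-methyl-4-(2-methylpropyl)-3-(prop-2-en-1-yl)chroman-2-one, via lithium enolate 5 (not isolated)
Conditions: LiN(iPr)2 (1.2 equiv), THF/DMPU, −78 °C; then allyl bromide, −78 → 0 °C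
Reagents that add atoms: allyl bromide, C=CCBr
Why: Alkylation of the tetrasubstituted lactone enolate on the face anti to the pseudoaxial C-4 isobutyl group (1,2-induction within the six-membered lactone) should place allyl trans and methyl cis to isobutyl, which fixes the quaternary centre relative to the benzylic one.

Step 4
Reactants: 6 (3R,4S)-5,7-dimethoxy-3-methyl-4-(2-methylpropyl)-3-(prop-2-en-1-yl)chroman-2-one
Product: 8 methyl (2R,3S)-2,5-dimethyl-2-(prop-2-en-1-yl)-3-(2,4,6-trimethoxyphenyl)hexanoate, via ring-opened dipotassium salt 7 (not isolated)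
Conditions: KOH (powdered, 4 equiv), DMSO, rt; then MeI (6 equiv), rt
Reagents that add atoms: potassium hydroxide, [K+].[OH-]; iodomethane, CI
Why: Saponification of the aryl lactone followed by exhaustive Williamson-type O-methylation of phenoxide and carboxylate releases the acyclic ester and completes the trimethoxyphenyl group without touching a stereocentre.

Step 5
Reactants: 8 methyl (2R,3S)-2,5-dimethyl-2-(prop-2-en-1-yl)-3-(2,4,6-trimethoxyphenyl)hexanoate
Product: 10 methyl (2R,3S)-2-(3-hydroxypropyl)-2,5-dimethyl-3-(2,4,6-trimethoxyphenyl)hexanoate, via B-alkyl-9-borabicyclononane 9 (not isolated)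
Conditions: 9-BBN (1.3 equiv), THF, 0 °C → rt; then 3 M NaOH, 30% H2O2, 0 °C
Reagents that add atoms: hydrogen peroxide, OO
Why: Anti-Markovnikov hydroboration of the terminal alkene with a bulky borane and oxidation of the C–B bond give the primary alcohol, while the hindered α-quaternary ester should survive the brief basic oxidation.

Step 6
Reactants: 10 methyl (2R,3S)-2-(3-hydroxypropyl)-2,5-dimethyl-3-(2,4,6-trimethoxyphenyl)hexanoate
Product: 11 methyl (2R,3S)-2,5-dimethyl-2-(3-oxopropyl)-3-(2,4,6-trimethoxyphenyl)hexanoate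
Conditions: Dess–Martin periodinane, CH2Cl2, rt
Reagents that add atoms: none
Why: Dess–Martin oxidation of a primary alcohol to the aldehyde under mild conditions that tolerate the electron-rich arene.

Step 7
Reactants: 11 methyl (2R,3S)-2,5-dimethyl-2-(3-oxopropyl)-3-(2,4,6-trimethoxyphenyl)hexanoate
Product: 12 methyl (2R,3S)-2-(3-cyclopropylidenepropyl)-2,5-dimethyl-3-(2,4,6-trimethoxyphenyl)hexanoate
Conditions: cyclopropyltriphenylphosphonium bromide (1.5 equiv), KOtBu (1.5 equiv), THF, 60 °C; then 11, 0 °C → rt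
Reagents that add atoms: cyclopropyltriphenylphosphonium bromide, [Br-].C1CC1[P+](c1ccccc1)(c1ccccc1)c1ccccc1
Why: Wittig olefination with the non-stabilised cyclopropylidene ylide installs the alkylidenecyclopropane at the aldehyde, and the hindered methyl ester should not compete.

Step 8
Reactants: 12 methyl (2R,3S)-2-(3-cyclopropylidenepropyl)-2,5-dimethyl-3-(2,4,6-trimethoxyphenyl)hexanoate
Product: 13 (2R,3R)-2-(3-cyclopropylidenepropyl)-2,5-dimethyl-3-(2,4,6-trimethoxyphenyl)hexan-1-ol
Conditions: LiAlH4, THF, 0 °C → reflux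
Reagents that add atoms: none
Why: Hydride reduction of the neopentyl ester to the primary alcohol; the strained but unpolarised alkene is inert to LiAlH4.

Step 9
Reactants: 13 (2R,3R)-2-(3-cyclopropylidenepropyl)-2,5-dimethyl-3-(2,4,6-trimethoxyphenyl)hexan-1-ol
Product: 14 (2R,3S)-2-(3-cyclopropylidenepropyl)-2,5-dimethyl-3-(2,4,6-trimethoxyphenyl)hexanal
Conditions: Dess–Martin periodinane, CH2Cl2, rt
Reagents that add atoms: none
Why: Dess–Martin oxidation gives the non-enolisable neopentyl aldehyde without acid that could open the alkylidenecyclopropane.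

Step 10
Reactants: 14 (2R,3S)-2-(3-cyclopropylidenepropyl)-2,5-dimethyl-3-(2,4,6-trimethoxyphenyl)hexanal
Product: 15 ethyl (3E,5S,6R)-5-(3-cyclopropylidenepropyl)-5,8-dimethyl-2-methylidene-6-(2,4,6-trimethoxyphenyl)non-3-enoate
Conditions: ethyl 2-(diethoxyphosphorylmethyl)acrylate (1.3 equiv), NaH, THF, 0 °C → rt; product kept cold and dilute and used at once
Reagents that add atoms: ethyl 2-(diethoxyphosphorylmethyl)acrylate, C=C(CP(=O)(OCC)OCC)C(=O)OCC
Why: Horner–Wadsworth–Emmons olefination with the allylic phosphonate builds the 2-carboethoxy-1,3-diene, the E geometry arising from the usual elimination of the equilibrating phosphonate adduct of a bulky aldehyde.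

Step 11
Reactants: 15 ethyl (3E,5S,6R)-5-(3-cyclopropylidenepropyl)-5,8-dimethyl-2-methylidene-6-(2,4,6-trimethoxyphenyl)non-3-enoate
Product: 16 ethyl (1S,3aS,8aS)-1-methyl-4-methylidene-1-[(1R)-3-methyl-1-(2,4,6-trimethoxyphenyl)butyl]-1,2,3,3a,4,5,6,8a-octahydroazulene-7-carboxylate
Conditions: Pd2(dba)3 (5 mol %), tris(2,4-di-tert-butylphenyl) phosphite (15 mol %), 1,4-dioxane (0.01 M), 100 °C
Reagents that add atoms: none
Why: Zerovalent palladium inserts into the strained distal C–C bond of the alkylidenecyclopropane to give a palladacyclobutane (a palladium-bound trimethylenemethane), which carbopalladates the proximal C-8=C-8a bond of the diene, forming C-3a–C-8a in a 5-exo closure of the cyclopentane through the three-atom tether and leaving a σ-alkyl/π-allyl palladium species; reductive elimination at the unsubstituted allyl terminus C-6 then forms C-5–C-6 and closes the seven-membered ring as the [4+3] mode of cycloaddition. The closest known reaction type is the palladium-catalysed intramolecular [4+3] cycloaddition of alkylidenecyclopropanes with tethered 1,3-dienes, applied here to a 2-carboalkoxy diene. C-3a is set relative to C-1 in the carbopalladation: a compact cis-fused transition state with the bulky arylalkyl group of C-1 anti to the dienyl arm should place 3a-H and 8a-H on the face of that group, that is 3a-H trans to the C-1 methyl group, while the centre formed at C-8a is erased in step 13. The step needs periselectivity for [4+3] over [3+2] closure, which the bulky phosphite and the unhindered CH2 terminus of the ester-bearing allyl unit should favour, and facial selectivity at C-3a, which rests on the quaternary centre; high dilution should hold back Diels–Alder dimerisation of the dienoate.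

Step 12
Reactants: 16 ethyl (1S,3aS,8aS)-1-methyl-4-methylidene-1-[(1R)-3-methyl-1-(2,4,6-trimethoxyphenyl)butyl]-1,2,3,3a,4,5,6,8a-octahydroazulene-7-carboxylate
Product: 17 ethyl (1S,3aR,4R,8aR)-1,4-dimethyl-1-[(1R)-3-methyl-1-(2,4,6-trimethoxyphenyl)butyl]-1,2,3,3a,4,5,6,8a-octahydroazulene-7-carboxylate
Conditions: H2 (1 atm), RhCl(PPh3)3 (10 mol %), benzene, rt
Reagents that add atoms: none
Why: Homogeneous hydrogenation with RhCl(PPh3)3 should reduce only the 1,1-disubstituted exocyclic alkene and, as with 2-alkylmethylenecycloalkanes that give the cis-vicinal product, deliver hydrogen to C-4 on the face of the neighbouring 3a-H, setting the C-4 methyl group cis to the cyclopentane bond of C-3a.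

Step 13
Reactants: 17 ethyl (1S,3aR,4R,8aR)-1,4-dimethyl-1-[(1R)-3-methyl-1-(2,4,6-trimethoxyphenyl)butyl]-1,2,3,3a,4,5,6,8a-octahydroazulene-7-carboxylate
Product: 19 ethyl (1R,3aR,4R,7R)-1,4-dimethyl-1-[(1R)-3-methyl-1-(2,4,6-trimethoxyphenyl)butyl]-1,2,3,3a,4,5,6,7-octahydroazulene-7-carboxylate, via lithium dienolate 18 (not isolated)
Conditions: LiN(iPr)2 (1.5 equiv), HMPA, THF, −78 → −40 °C; then AcOH, −78 °C
Reagents that add atoms: none
Why: Deconjugative protonation: γ-deprotonation at C-8a gives the extended enolate, and kinetic protonation at the α-carbon C-7 moves the double bond to C-8=C-8a; the proton is expected to enter axially on the face of C-7 anti to the C-6–C-5 bond of the half-chair-like dienolate (C-4 above, C-5 below its plane), which would leave the ester on the lower face (7R).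

Step 14
Reactants: 19 ethyl (1R,3aR,4R,7R)-1,4-dimethyl-1-[(1R)-3-methyl-1-(2,4,6-trimethoxyphenyl)butyl]-1,2,3,3a,4,5,6,7-octahydroazulene-7-carboxylate
Product: 20 2-{(1R,3aR,4R,7R)-1,4-dimethyl-1-[(1R)-3-methyl-1-(2,4,6-trimethoxyphenyl)butyl]-1,2,3,3a,4,5,6,7-octahydroazulen-7-yl}propan-2-ol
Conditions: MeLi (4 equiv), CeCl3 (anhydrous, 4 equiv), THF, −78 °C; then water
Reagents that add atoms: methyllithium, [Li]C
Why: Double addition of a weakly basic organocerium methyl nucleophile to the ester gives the tertiary carbinol while avoiding enolisation that would epimerise C-7 or reconjugate the alkene.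

Step 15
Reactants: 20 2-{(1R,3aR,4R,7R)-1,4-dimethyl-1-[(1R)-3-methyl-1-(2,4,6-trimethoxyphenyl)butyl]-1,2,3,3a,4,5,6,7-octahydroazulen-7-yl}propan-2-ol
Product: 22 5-{(1R)-1-[(1R,3aR,4R,7R)-7-(2-hydroxypropan-2-yl)-1,4-dimethyl-1,2,3,3a,4,5,6,7-octahydroazulen-1-yl]-3-methylbutyl}-2,4,6-trimethoxybenzene-1,3-dicarbaldehyde, via lithium aminoalkoxide monoadduct 21 (not isolated)
Conditions: n-BuLi (2.2 equiv), TMEDA, THF, 0 °C; DMF (1.1 equiv), −78 °C; n-BuLi (1.5 equiv), −78 → 0 °C; DMF (excess), −78 °C → rt; then 1 M HCl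
Reagents that add atoms: N,N-dimethylformamide, CN(C)C=O
Why: Directed ortho-metalation at each arene C–H flanked by two methoxy groups and formylation with DMF, the first formyl group staying masked as its lithium α-aminoalkoxide during the second lithiation and the tertiary alcohol being protected as its alkoxide.

Step 16
Reactants: 22 5-{(1R)-1-[(1R,3aR,4R,7R)-7-(2-hydroxypropan-2-yl)-1,4-dimethyl-1,2,3,3a,4,5,6,7-octahydroazulen-1-yl]-3-methylbutyl}-2,4,6-trimethoxybenzene-1,3-dicarbaldehyde
Product: 23 5-{(1R)-1-[(1R,3aR,4R,7R)-7-(2-hydroxypropan-2-yl)-1,4-dimethyl-1,2,3,3a,4,5,6,7-octahydroazulen-1-yl]-3-methylbutyl}-2,4,6-trihydroxybenzene-1,3-dicarbaldehyde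
Conditions: NaSEt (excess), DMF, 110 °C; then 1 M HCl
Reagents that add atoms: none
Why: Nucleophilic demethylation of the three aryl methyl ethers by thiolate at methyl, each ether being activated by an ortho formyl group, under basic conditions that spare the tertiary alcohol and the trisubstituted alkene.

**Compound list**

1 | 5,7-dimethoxycoumarin (5,7-dimethoxy-2H-chromen-2-one) | O=C1C=Cc2c(OC)cc(OC)cc2O1 | starting material
2 | (4R)-5,7-dimethoxy-4-(2-methylpropyl)chroman-2-one | CC(C)C[C@@H]1CC(=O)Oc2cc(OC)cc(OC)c21 | intermediate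
3 | lithium enolate of 2 | [Li+].CC(C)C[C@@H]1C=C([O-])Oc2cc(OC)cc(OC)c21 | intermediate
4 | (3R,4R)-5,7-dimethoxy-3-methyl-4-(2-methylpropyl)chroman-2-one (methyl trans to isobutyl) | CC(C)C[C@@H]1[C@@H](C)C(=O)Oc2cc(OC)cc(OC)c21 | intermediate
5 | lithium enolate of 4 | [Li+].CC(C)C[C@@H]1C(C)=C([O-])Oc2cc(OC)cc(OC)c21 | intermediate
6 | (3R,4S)-5,7-dimethoxy-3-methyl-4-(2-methylpropyl)-3-(prop-2-en-1-yl)chroman-2-one (allyl trans, methyl cis to isobutyl) | CC(C)C[C@@H]1[C@@](C)(CC=C)C(=O)Oc2cc(OC)cc(OC)c21 | intermediate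
7 | dipotassium (2R,3S)-3-(2,4-dimethoxy-6-oxidophenyl)-2,5-dimethyl-2-(prop-2-en-1-yl)hexanoate | [K+].[K+].CC(C)C[C@@H](c1c([O-])cc(OC)cc1OC)[C@@](C)(CC=C)C([O-])=O | intermediate
8 | methyl (2R,3S)-2,5-dimethyl-2-(prop-2-en-1-yl)-3-(2,4,6-trimethoxyphenyl)hexanoate | CC(C)C[C@@H](c1c(OC)cc(OC)cc1OC)[C@@](C)(CC=C)C(=O)OC | intermediate
9 | methyl (2R,3S)-2-[3-(9-borabicyclo[3.3.1]nonan-9-yl)propyl]-2,5-dimethyl-3-(2,4,6-trimethoxyphenyl)hexanoate | CC(C)C[C@@H](c1c(OC)cc(OC)cc1OC)[C@@](C)(CCCB1C2CCCC1CCC2)C(=O)OC | intermediate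
10 | methyl (2R,3S)-2-(3-hydroxypropyl)-2,5-dimethyl-3-(2,4,6-trimethoxyphenyl)hexanoate | CC(C)C[C@@H](c1c(OC)cc(OC)cc1OC)[C@@](C)(CCCO)C(=O)OC | intermediate
11 | methyl (2R,3S)-2,5-dimethyl-2-(3-oxopropyl)-3-(2,4,6-trimethoxyphenyl)hexanoate | CC(C)C[C@@H](c1c(OC)cc(OC)cc1OC)[C@@](C)(CCC=O)C(=O)OC | intermediate
12 | methyl (2R,3S)-2-(3-cyclopropylidenepropyl)-2,5-dimethyl-3-(2,4,6-trimethoxyphenyl)hexanoate | CC(C)C[C@@H](c1c(OC)cc(OC)cc1OC)[C@@](C)(CCC=C1CC1)C(=O)OC | intermediate
13 | (2R,3R)-2-(3-cyclopropylidenepropyl)-2,5-dimethyl-3-(2,4,6-trimethoxyphenyl)hexan-1-ol | CC(C)C[C@@H](c1c(OC)cc(OC)cc1OC)[C@@](C)(CCC=C1CC1)CO | intermediate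
14 | (2R,3S)-2-(3-cyclopropylidenepropyl)-2,5-dimethyl-3-(2,4,6-trimethoxyphenyl)hexanal | CC(C)C[C@@H](c1c(OC)cc(OC)cc1OC)[C@@](C)(CCC=C1CC1)C=O | intermediate
15 | ethyl (3E,5S,6R)-5-(3-cyclopropylidenepropyl)-5,8-dimethyl-2-methylidene-6-(2,4,6-trimethoxyphenyl)non-3-enoate | CC(C)C[C@@H](c1c(OC)cc(OC)cc1OC)[C@@](C)(CCC=C1CC1)/C=C/C(=C)C(=O)OCC | intermediate
16 | ethyl (1S,3aS,8aS)-1-methyl-4-methylidene-1-[(1R)-3-methyl-1-(2,4,6-trimethoxyphenyl)butyl]-1,2,3,3a,4,5,6,8a-octahydroazulene-7-carboxylate | CC(C)C[C@@H](c1c(OC)cc(OC)cc1OC)[C@@]1(C)CC[C@H]2[C@@H]1C=C(C(=O)OCC)CCC2=C | intermediate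
17 | ethyl (1S,3aR,4R,8aR)-1,4-dimethyl-1-[(1R)-3-methyl-1-(2,4,6-trimethoxyphenyl)butyl]-1,2,3,3a,4,5,6,8a-octahydroazulene-7-carboxylate | CC(C)C[C@@H](c1c(OC)cc(OC)cc1OC)[C@@]1(C)CC[C@H]2[C@@H]1C=C(C(=O)OCC)CC[C@H]2C | intermediate
18 | lithium dienolate of 17 (C-8=C-8a, C-7=C(OEt)OLi) | [Li+].CC(C)C[C@@H](c1c(OC)cc(OC)cc1OC)[C@@]1(C)CC[C@H]2C1=CC(=C([O-])OCC)CC[C@H]2C | intermediate
19 | ethyl (1R,3aR,4R,7R)-1,4-dimethyl-1-[(1R)-3-methyl-1-(2,4,6-trimethoxyphenyl)butyl]-1,2,3,3a,4,5,6,7-octahydroazulene-7-carboxylate | CC(C)C[C@@H](c1c(OC)cc(OC)cc1OC)[C@@]1(C)CC[C@H]2C1=C[C@H](C(=O)OCC)CC[C@H]2C | intermediate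
20 | 2-{(1R,3aR,4R,7R)-1,4-dimethyl-1-[(1R)-3-methyl-1-(2,4,6-trimethoxyphenyl)butyl]-1,2,3,3a,4,5,6,7-octahydroazulen-7-yl}propan-2-ol | CC(C)C[C@@H](c1c(OC)cc(OC)cc1OC)[C@@]1(C)CC[C@H]2C1=C[C@H](C(C)(C)O)CC[C@H]2C | intermediate
21 | dilithium salt of the mono-formylation adduct of 20 (aryl-CH(OLi)NMe2, tertiary lithium alkoxide) | [Li+].[Li+].CC(C)C[C@@H](c1c(OC)c(C([O-])N(C)C)c(OC)cc1OC)[C@@]1(C)CC[C@H]2C1=C[C@H](C(C)(C)[O-])CC[C@H]2C | intermediate
22 | 5-{(1R)-1-[(1R,3aR,4R,7R)-7-(2-hydroxypropan-2-yl)-1,4-dimethyl-1,2,3,3a,4,5,6,7-octahydroazulen-1-yl]-3-methylbutyl}-2,4,6-trimethoxybenzene-1,3-dicarbaldehyde | CC(C)C[C@@H](c1c(OC)c(C=O)c(OC)c(C=O)c1OC)[C@@]1(C)CC[C@H]2C1=C[C@H](C(C)(C)O)CC[C@H]2C | intermediate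
23 | 5-{(1R)-1-[(1R,3aR,4R,7R)-7-(2-hydroxypropan-2-yl)-1,4-dimethyl-1,2,3,3a,4,5,6,7-octahydroazulen-1-yl]-3-methylbutyl}-2,4,6-trihydroxybenzene-1,3-dicarbaldehyde | CC(C)C[C@@H](c1c(O)c(C=O)c(O)c(C=O)c1O)[C@@]1(C)CC[C@H]2C1=C[C@H](C(C)(C)O)CC[C@H]2C | target

Total step count: 16. Longest linear sequence: 16 steps (from 1).

**Steps most likely to fail**

1. Step 11 (key cycloaddition). What may go wrong:
   - reductive elimination at the internal allyl terminus C-8 instead of C-6, giving [3+2] closure;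
   - slow carbopalladation next to the quaternary C-1;
   - bimolecular Diels–Alder dimerisation of the dienoate at 100 °C;
   - insufficient facial bias at C-3a.

   Fallback, a stepwise ring expansion instead of the direct [4+3] closure: setting out from 15, the cycloaddition would be run with the small ligand P(OiPr)3 (Pd2(dba)3, dioxane, 100 °C) so that the five-membered ring closes on purpose. This would give the [3+2] adduct ethyl 2-{cis-fused 6-methyl-3-methylidene-6-[(1R)-3-methyl-1-(2,4,6-trimethoxyphenyl)butyl]octahydropentalen-1-yl}prop-2-enoate F1. Its 1,5-diene (exocyclic methylene–ring CH2–ring CH–acrylate) would then be heated (o-dichlorobenzene, 180 °C) to effect a Cope rearrangement, a two-carbon ring expansion of the methylenecyclopentane that comes back to the route at 16.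

2. Step 13 (deconjugative protonation). What may go wrong:
   - incomplete γ-deprotonation of the hindered 8a-H;
   - γ-reprotonation back to the conjugated ester;
   - protonation of C-7 on the wrong face.

   Fallback, an isolable neutral dienol ether instead of a lithium dienolate: setting out from 17, soft enolisation with t-BuMe2SiOTf/Et3N (CH2Cl2, 0 °C → rt) would remove 8a-H from the O-silylated oxocarbenium ion and give the silyl ketene acetal tert-butyl{[ethoxy(azulen-7-ylidene)methyl]oxy}dimethylsilane derivative of 17 F2. It would be protodesilylated at −78 °C with HF·pyridine, or with a hindered phenol and a fluoride source, so that the size of the proton donor can be varied to steer the face of C-7. The sequence comes back to the route at 19.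

3. Step 12 (hydrogenation). What may go wrong: delivery of hydrogen to the wrong face of the exocyclic alkene, or slow reduction next to the ring fusion.

**Further compounds**

F1 | step 11 | ethyl 2-{cis-fused 6-methyl-3-methylidene-6-[(1R)-3-methyl-1-(2,4,6-trimethoxyphenyl)butyl]octahydropentalen-1-yl}prop-2-enoate | CC(C)C[C@@H](c1c(OC)cc(OC)cc1OC)[C@@]1(C)CC[C@H]2[C@@H]1C(C(=C)C(=O)OCC)CC2=C
F2 | step 13 | silyl ketene acetal of 17 (C-8=C-8a, C-7=C(OEt)OSiMe2t-Bu) | CC(C)C[C@@H](c1c(OC)cc(OC)cc1OC)[C@@]1(C)CC[C@H]2C1=CC(=C(OCC)O[Si](C)(C)C(C)(C)C)CC[C@H]2C
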